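The route rests on disconnecting the C2=C3 bond of the pyrrole ring. The benzo ring already bears the C4 and C6 bromines, a CH2–PPh3+ group on C3a and an ethyl oxamate on the nitrogen that becomes N1. An intramolecular Wittig reaction between the benzylic ylide and the N1-bound amide carbonyl forms C2=C3 and closes the five-membered ring in one operation, leaving an ester at C2. The precursor is a 2,4-dibromo-6-(ethoxyoxalylamino)benzylphosphonium bromide, reached in four steps from 2,4-dibromo-6-nitrotoluene. Afterwards the C2 carboxyl group is exchanged for bromine while C3 is brominated, giving the 2,3,4,6-tetrabromo pattern.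

Key step: step 5

Remark: the bromines ortho and para to the methyl group of 1 and its ortho nitro group map unchanged onto C4–Br, C6–Br and N1 of the target; the oxamate N–H is carried unprotected, so step 5 uses only about one equivalent of a non-nucleophilic base.

Step 1
Reactants: 1 2,4-dibromo-6-nitrotoluene (1,5-dibromo-2-methyl-3-nitrobenzene)
Product: 2 2,4-dibromo-6-nitrobenzyl bromide (1,5-dibromo-2-(bromomethyl)-3-nitrobenzene)
Conditions: NBS (1.1 equiv), AIBN (cat.), PhCF3, 90 °C
Reagents that add atoms: N-bromosuccinimide, O=C1CCC(=O)N1Br
Why: Wohl–Ziegler radical bromination should attack only the benzylic methyl C–H bonds, the nitro group and aryl bromides being inert to the bromine radical chain, and stopping short of full conversion limits the dibromide.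

Step 2
Reactants: 2 2,4-dibromo-6-nitrobenzyl bromide; 3 triphenylphosphine
Product: 4 (2,4-dibromo-6-nitrobenzyl)triphenylphosphonium bromide
Conditions: PPh3 (1.05 equiv), toluene, 90 °C; salt collected by filtration
Reagents that add atoms: triphenylphosphine, c1ccc(cc1)P(c1ccccc1)c1ccccc1
Why: SN2 quaternization of the phosphine by a primary benzylic bromide (phosphonium salt formation) should proceed despite the two ortho substituents, at a temperature far below that needed for phosphine deoxygenation of the nitro group.

Step 3
Reactants: 4 (2,4-dibromo-6-nitrobenzyl)triphenylphosphonium bromide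
Product: 5 (2-amino-4,6-dibromobenzyl)triphenylphosphonium bromide
Conditions: Fe powder, 48% aq HBr, EtOH, 70 °C; NaHCO3 work-up
Reagents that add atoms: none
Why: Béchamp-type iron/acid nitro reduction should give the aniline without cleaving aryl C–Br bonds, and the acidic medium prevents ylide formation or hydroxide-induced P–C cleavage while keeping bromide as the counter-ion.

Step 4
Reactants: 5 (2-amino-4,6-dibromobenzyl)triphenylphosphonium bromide; 6 ethyl chlorooxoacetate
Product: 7 [2,4-dibromo-6-(ethoxyoxalylamino)benzyl]triphenylphosphonium bromide
Conditions: ClCOCO2Et (1.2 equiv), pyridine (1.5 equiv), CH2Cl2, 0 °C to rt; aq NaBr wash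
Reagents that add atoms: ethyl chlorooxoacetate, CCOC(=O)C(Cl)=O
Why: N-acylation of the aniline by the acid chloride should occur at the acyl chloride carbonyl rather than the ester, with pyridine as an acid scavenger far too weak to deprotonate the benzylic phosphonium.

Step 5
Reactants: 7 [2,4-dibromo-6-(ethoxyoxalylamino)benzyl]triphenylphosphonium bromide
Product: 9 ethyl 4,6-dibromo-1H-indole-2-carboxylate, via benzylic phosphonium ylide 8 (not isolated)
Conditions: KN(SiMe3)2 (1.05 equiv), THF/toluene, 0 °C then 90 °C
Reagents that add atoms: none
Why: One equivalent of base removes a single acidic proton from 7, and the amidate and ylide forms interconvert by proton transfer, so that ylide 8, which keeps the neutral N1-bound carbonyl, adds through its benzylic carbon to that carbonyl and the oxaphosphetane collapses to C2=C3 with loss of triphenylphosphine oxide. This is the intramolecular Wittig olefination of (2-acylaminobenzyl)triphenylphosphonium salts that gives 2-substituted indoles, applied here with an oxamate as the acyl group. The pyrrole ring closes in a 5-exo-trig mode, the attacked C=O lying outside the forming five-membered ring, and no stereocenter is created. The step needs chemoselectivity for the amide over the ester carbonyl: attack at the amide carbon gives a five-membered ring that aromatizes to the indole, and the neighbouring ester makes that carbonyl more electrophilic, whereas attack at the ester would be a slower six-membered acylation. The non-nucleophilic base, used without excess, avoids ester exchange and a doubly deprotonated, unreactive species. The metal-free, non-reducing conditions leave the C4 and C6 aryl bromides untouched.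

Step 6
Reactants: 9 ethyl 4,6-dibromo-1H-indole-2-carboxylate
Product: 10 4,6-dibromo-1H-indole-2-carboxylic acid
Conditions: LiOH·H2O (3 equiv), THF/H2O, 50 °C; then 1 M HCl to pH 2
Reagents that add atoms: lithium hydroxide, [Li+].[OH-]
Why: Hydroxide-mediated ester saponification followed by acidification should give the free acid, the aryl bromides and the indole N–H being unaffected.

Step 7
Reactants: 10 4,6-dibromo-1H-indole-2-carboxylic acid
Product: 12 2,3,4,6-tetrabromo-1H-indole, via 3,4,6-tribromo-1H-indole-2-carboxylic acid 11 (not isolated)
Conditions: NBS (2.05 equiv), DMF, 0 °C to rt, dark; aq Na2S2O3 work-up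
Reagents that add atoms: N-bromosuccinimide, O=C1CCC(=O)N1Br
Why: Electrophilic aromatic bromination at the most nucleophilic position C3 should give 11, after which the second equivalent effects ipso-bromodecarboxylation at C2 (halodecarboxylation of an electron-rich heteroarene carboxylic acid, bromonium attack then loss of CO2 and rearomatization), while the benzo positions C5 and C7 are deactivated by the ring bromines.

Compound list
1 | 2,4-dibromo-6-nitrotoluene (1,5-dibromo-2-methyl-3-nitrobenzene) | Cc1c(Br)cc(Br)cc1[N+](=O)[O-] | starting material
2 | 2,4-dibromo-6-nitrobenzyl bromide | BrCc1c(Br)cc(Br)cc1[N+](=O)[O-] | intermediate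
3 | triphenylphosphine | c1ccc(cc1)P(c1ccccc1)c1ccccc1 | starting material
4 | (2,4-dibromo-6-nitrobenzyl)triphenylphosphonium bromide | [O-][N+](=O)c1cc(Br)cc(Br)c1C[P+](c1ccccc1)(c1ccccc1)c1ccccc1.[Br-] | intermediate
5 | (2-amino-4,6-dibromobenzyl)triphenylphosphonium bromide | Nc1cc(Br)cc(Br)c1C[P+](c1ccccc1)(c1ccccc1)c1ccccc1.[Br-] | intermediate
6 | ethyl chlorooxoacetate | CCOC(=O)C(Cl)=O | starting material
7 | [2,4-dibromo-6-(ethoxyoxalylamino)benzyl]triphenylphosphonium bromide | CCOC(=O)C(=O)Nc1cc(Br)cc(Br)c1C[P+](c1ccccc1)(c1ccccc1)c1ccccc1.[Br-] | intermediate
8 | ethyl 2-{[3,5-dibromo-2-(triphenylphosphoranylidenemethyl)phenyl]amino}-2-oxoacetate (benzylic phosphonium ylide) | CCOC(=O)C(=O)Nc1cc(Br)cc(Br)c1C=P(c1ccccc1)(c1ccccc1)c1ccccc1 | intermediate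
9 | ethyl 4,6-dibromo-1H-indole-2-carboxylate | CCOC(=O)c1cc2c(Br)cc(Br)cc2[nH]1 | intermediate
10 | 4,6-dibromo-1H-indole-2-carboxylic acid | OC(=O)c1cc2c(Br)cc(Br)cc2[nH]1 | intermediate
11 | 3,4,6-tribromo-1H-indole-2-carboxylic acid | OC(=O)c1[nH]c2cc(Br)cc(Br)c2c1Br | intermediate
12 | 2,3,4,6-tetrabromo-1H-indole | Brc1cc(Br)c2c(Br)c(Br)[nH]c2c1 | target

Total step count: 7
Longest linear sequence: 7 steps (1 to 12)

Steps most likely to fail

Step 5. Proton removal could settle on the amide nitrogen and stall the closure, the ylide could acylate at the ester carbonyl, or traces of water could cleave the benzylic P–C bond. The fallback leaves the Wittig closure and builds the same indole ester by a Reissert sequence. It sets out from 1: condensation with diethyl oxalate and KOEt in Et2O/EtOH, then acidification with HCl, should give ethyl 3-(2,4-dibromo-6-nitrophenyl)-2-oxopropanoate F1. Reductive cyclization of F1 with Fe powder in AcOH at 80 °C should close the N1–C2 bond, and the route is rejoined at 9.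

Step 7. Excess electrophilic bromine could oxidize the electron-rich N–H indole, the ipso-substitution at C2 could stop before loss of CO2, or bromination could spill onto C5 or C7. The fallback separates decarboxylation from bromination. It sets out from 10: protodecarboxylation with catalytic Cu2O and 1,10-phenanthroline in NMP/quinoline at about 170 °C should give 4,6-dibromo-1H-indole F2. Stepwise electrophilic bromination of F2 at C3 and then C2 with NBS (2 equiv) in DMF at 0 °C returns to the route at 12.

Step 1. Radical chain propagation at the electron-poor, doubly ortho-flanked methyl group could be slow, and a second benzylic bromination could compete. The fallback functionalizes the methyl group through its acidity instead. It sets out from 1: condensation with Me2NCH(OMe)2 and catalytic pyrrolidine in DMF at 110 °C should give (E)-2-(2,4-dibromo-6-nitrophenyl)-N,N-dimethylethen-1-amine F3. Oxidative cleavage of the enamine double bond with NaIO4 in aqueous THF should give 2,4-dibromo-6-nitrobenzaldehyde F4. Reduction with NaBH4 in MeOH should give (2,4-dibromo-6-nitrophenyl)methanol F5, and PBr3 in CH2Cl2 at 0 °C converts F5 into the bromide, rejoining the route at 2.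

Further compounds
F1 | step 5 | ethyl 3-(2,4-dibromo-6-nitrophenyl)-2-oxopropanoate | CCOC(=O)C(=O)Cc1c(Br)cc(Br)cc1[N+](=O)[O-]
F2 | step 7 | 4,6-dibromo-1H-indole | Brc1cc(Br)c2cc[nH]c2c1
F3 | step 1 | (E)-2-(2,4-dibromo-6-nitrophenyl)-N,N-dimethylethen-1-amine | CN(C)/C=C/c1c(Br)cc(Br)cc1[N+](=O)[O-]
F4 | step 1 | 2,4-dibromo-6-nitrobenzaldehyde | O=Cc1c(Br)cc(Br)cc1[N+](=O)[O-]
F5 | step 1 | (2,4-dibromo-6-nitrophenyl)methanol | OCc1c(Br)cc(Br)cc1[N+](=O)[O-]
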